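**Plan**
Cuts: the aryl–prenyl bonds at C6 (ring A) and C3' (ring B) go back to aryl bromides. C4–C4a of ring C goes back to an intramolecular Friedel–Crafts acylation. C2–C3 goes back to a carbene C–H insertion between a ring A anisole and a ring B aryldiazoacetate.
Enabling feature: C2 is an unsubstituted CH2 between O1 (on C8a of ring A) and C3, and C3 carries ring B and the C4 carbonyl. C2 is therefore the carbon of an aryl methyl ether, C3 a donor/acceptor carbene carbon, and C4 its ester carbon.
Forward order: rings A and B are bought as arenes and dressed separately (steps 1–4 and 5–7), then joined through C2–C3 (step 8). Ring C closes at C4–C4a (step 10), both prenyl groups enter in one double Stille coupling (step 11), and fluoride frees the phenols (step 12).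
Stereochemistry: C3 is the only stereocentre. The chiral dirhodium carboxylate sets it as R in step 8. Every later step is run without base, because H3 is benzylic and alpha to a carbonyl group.
Spectator groups: both prenyl sites are carried as bromides. Ring A oxygens are TBS ethers and the ring B oxygen is a TIPS ether.

Key step: step 8

Catalyst: Rh2(BPCP)4 (BPCP = 1-(biphenyl-4-yl)-2,2-diphenylcyclopropane-1-carboxylate) is used in this step as a single antipode.

**Route**

Step 1
Reactants: 1 5-methoxyresorcinol
Product: 2 1-methoxy-3,5-bis(methoxymethoxy)benzene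
Conditions: MOMCl (2.5 equiv), i-Pr2NEt (3 equiv), CH2Cl2, 0 °C → rt
Reagents that add atoms: chloromethyl methyl ether, COCCl
Why: O-alkylation of both phenols with the reactive chloromethyl ether (Williamson-type acetal protection) puts the two strongest ortho-directing groups where step 2 needs them.

Step 2
Reactants: 2 1-methoxy-3,5-bis(methoxymethoxy)benzene
Product: 4 2-bromo-5-methoxy-1,3-bis(methoxymethoxy)benzene, via aryllithium 3 (not isolated)
Conditions: n-BuLi (1.2 equiv), THF, 0 °C, 1 h; BrCH2CH2Br (1.5 equiv), −78 °C → rt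
Reagents that add atoms: 1,2-dibromoethane, BrCCBr; n-butyllithium, [Li]CCCC (its lithium stands only in 3)
Why: Directed ortho-metalation occurs at the one ring position chelated by two OMOM groups rather than next to the weaker OMe director, and aryllithium 3 abstracts bromine from 1,2-dibromoethane with loss of ethene.

Step 3
Reactants: 4 2-bromo-5-methoxy-1,3-bis(methoxymethoxy)benzene
Product: 5 2-bromo-5-methoxybenzene-1,3-diol
Conditions: HCl (3 M aq.), MeOH, 45 °C
Reagents that add atoms: none
Why: Acid-catalysed acetal methanolysis removes the MOM groups, whose OCH2O and OCH3 hydrogens would compete with the methyl ether in step 8, and leaves the aryl methyl ether and the bromide untouched.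

Step 4
Reactants: 5 2-bromo-5-methoxybenzene-1,3-diol
Product: 6 4-bromo-3,5-bis(tert-butyldimethylsilyloxy)anisole
Conditions: TBSCl (2.5 equiv), imidazole (5 equiv), DMF, rt
Reagents that add atoms: tert-butyldimethylsilyl chloride, CC(C)(C)[Si](C)(C)Cl
Why: Imidazole-promoted O-silylation of phenols gives TBS ethers that have no heteroatom-activated C–H bond, flank both free ring positions for step 8, and are small enough for ring C to close beside one of them and for palladium to insert between them later.

Step 5
Reactants: 7 3-bromo-4-hydroxyphenylacetic acid; 8 2,2,2-trichloroethanol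
Product: 9 2,2,2-trichloroethyl 2-(3-bromo-4-hydroxyphenyl)acetate
Conditions: 8 (2 equiv), p-TsOH·H2O (cat.), toluene, reflux, Dean–Stark trap
Reagents that add atoms: 2,2,2-trichloroethanol 8, OCC(Cl)(Cl)Cl
Why: Fischer esterification with azeotropic removal of water acylates only alcohol 8, since the phenol of 7 is not esterified under acid catalysis.

Step 6
Reactants: 9 2,2,2-trichloroethyl 2-(3-bromo-4-hydroxyphenyl)acetate
Product: 10 2,2,2-trichloroethyl 2-[3-bromo-4-(triisopropylsilyloxy)phenyl]acetate
Conditions: TIPSCl (1.2 equiv), imidazole (2.5 equiv), DMF, rt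
Reagents that add atoms: triisopropylsilyl chloride, CC(C)[Si](Cl)(C(C)C)C(C)C
Why: Imidazole-promoted O-silylation; the bulkier TIPS group is chosen for ring B because it must survive DBU in step 7 and crowds only one ortho neighbour.

Step 7
Reactants: 10 2,2,2-trichloroethyl 2-[3-bromo-4-(triisopropylsilyloxy)phenyl]acetate
Product: 11 2,2,2-trichloroethyl 2-diazo-2-[3-bromo-4-(triisopropylsilyloxy)phenyl]acetate
Conditions: p-ABSA (1.3 equiv), DBU (1.5 equiv), MeCN, 0 °C → rt
Reagents that add atoms: 4-acetamidobenzenesulfonyl azide, CC(=O)Nc1ccc(cc1)S(=O)(=O)N=[N+]=[N-]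
Why: Regitz diazo transfer: DBU deprotonates the doubly activated benzylic CH2 and the sulfonyl azide hands over N2, a standard entry to trichloroethyl aryldiazoacetates.

Step 8
Reactants: 6 4-bromo-3,5-bis(tert-butyldimethylsilyloxy)anisole; 11 2,2,2-trichloroethyl 2-diazo-2-[3-bromo-4-(triisopropylsilyloxy)phenyl]acetate
Product: 13 2,2,2-trichloroethyl (R)-3-[4-bromo-3,5-bis(tert-butyldimethylsilyloxy)phenoxy]-2-[3-bromo-4-(triisopropylsilyloxy)phenyl]propanoate, via rhodium carbene 12 (not isolated)
Conditions: 6 (1.0 equiv), Rh2(BPCP)4 (1 mol %, the enantiomer that delivers (R)-13), 4 Å MS, CH2Cl2, reflux; 11 (1.5 equiv) in CH2Cl2 added over 3 h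
Reagents that add atoms: none
Why: The catalyst expels N2 from 11 to give the electrophilic donor/acceptor carbene 12, which engages one C–H bond of the O1 methyl group of 6 in a concerted, asynchronous three-centre transition state with partial hydride transfer, the cationic character developing at C2 being carried by the lone pair of O1 as C2–C3 forms. The closest known reaction type is the enantioselective intermolecular C–H insertion of trichloroethyl aryldiazoacetates into the primary C–H bonds of methyl ethers, aryl methyl ethers among them, under dirhodium triarylcyclopropanecarboxylate catalysis. No ring closes; the step only joins the ring A and ring B fragments. The one new stereocentre, C3, is controlled by the chiral carboxylate pocket, which leaves a single face of the carbene open to the incoming C–H bond, and the catalyst antipode is chosen for R. The step needs selectivity for the methyl group over the ring: the position para to OMe is blocked by bromine, the two ring C–H carbons have no neighbouring C–H for cyclopropanation and each lies between an alkoxy and a silyloxy group, the silyl groups and the OCH2CCl3 unit offer no activated C–H bond, and the bulky catalyst prefers the most exposed primary site. Alkenes would be cyclopropanated or attacked at their allylic hydrogens, which is why both prenyl positions are still bromides here.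

Step 9
Reactants: 13 2,2,2-trichloroethyl (R)-3-[4-bromo-3,5-bis(tert-butyldimethylsilyloxy)phenoxy]-2-[3-bromo-4-(triisopropylsilyloxy)phenyl]propanoate
Product: 14 (R)-3-[4-bromo-3,5-bis(tert-butyldimethylsilyloxy)phenoxy]-2-[3-bromo-4-(triisopropylsilyloxy)phenyl]propanoic acid
Conditions: Zn dust (10 equiv), AcOH/THF (1:1), rt
Reagents that add atoms: none
Why: Reductive trichloroethyl ester cleavage (zinc reduces a C–Cl bond and the organozinc fragments to 1,1-dichloroethene and carboxylate) runs in a weakly acidic medium in which aryl bromides, aryl silyl ethers and C3 persist and base-induced loss of the ring A phenoxide cannot start.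

Step 10
Reactants: 14 (R)-3-[4-bromo-3,5-bis(tert-butyldimethylsilyloxy)phenoxy]-2-[3-bromo-4-(triisopropylsilyloxy)phenyl]propanoic acid
Product: 16 (3R)-6-bromo-3-[3-bromo-4-(triisopropylsilyloxy)phenyl]-5,7-bis(tert-butyldimethylsilyloxy)chroman-4-one, via acid chloride 15 (not isolated)
Conditions: (COCl)2 (1.5 equiv), DMF (cat.), CH2Cl2, 0 °C → rt; evaporate; (CF3)2CHOH/CH2Cl2, 0 °C → rt
Reagents that add atoms: oxalyl chloride, O=C(Cl)C(=O)Cl (its chlorine stands only in 15)
Why: Intramolecular Friedel–Crafts acylation: chloride 15 is made without amine base so that no ketene can form, hexafluoroisopropanol activates it by hydrogen bonding, and the attacked carbon is ortho to O1, ortho to one silyloxy group and para to the other, with the two candidate positions equivalent by symmetry, so a single six-membered ketone with C3 unchanged should result.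

Step 11
Reactants: 16 (3R)-6-bromo-3-[3-bromo-4-(triisopropylsilyloxy)phenyl]-5,7-bis(tert-butyldimethylsilyloxy)chroman-4-one; 17 tributyl(3-methylbut-2-enyl)stannane
Product: 18 (3R)-5,7-bis(tert-butyldimethylsilyloxy)-6-(3-methylbut-2-enyl)-3-[3-(3-methylbut-2-enyl)-4-(triisopropylsilyloxy)phenyl]chroman-4-one
Conditions: 17 (3 equiv), Pd(P(t-Bu)3)2 (10 mol %), toluene (degassed), 80 °C
Reagents that add atoms: tributyl(3-methylbut-2-enyl)stannane 17, CC(C)=CC[Sn](CCCC)(CCCC)CCCC
Why: Stille coupling: the monoligated zerovalent palladium released from Pd(P(t-Bu)3)2 inserts even into di-ortho-substituted aryl bromides, the allylic stannane transmetalates without fluoride or base, and reductive elimination at the unsubstituted allyl terminus, reinforced by the crowded aryl partners, should give linear prenyl groups while the neutral medium spares C3.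

Step 12
Reactants: 18 (3R)-5,7-bis(tert-butyldimethylsilyloxy)-6-(3-methylbut-2-enyl)-3-[3-(3-methylbut-2-enyl)-4-(triisopropylsilyloxy)phenyl]chroman-4-one
Product: 19 (3R)-5,7-dihydroxy-3-[4-hydroxy-3-(3-methylbut-2-enyl)phenyl]-6-(3-methylbut-2-enyl)chroman-4-one
Conditions: Et3N·3HF (5 equiv), THF, 0 °C → rt; pH 6 buffer work-up
Reagents that add atoms: none
Why: Fluoride-driven cleavage of aryl silyl ethers by the slightly acidic Et3N·3HF keeps phenoxide and enolate concentrations negligible, so C3 should hold and the ortho-prenyl phenols should not cyclise to chromans.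

**Compound list**
1 | 5-methoxyresorcinol | COc1cc(O)cc(O)c1 | starting material
2 | 1-methoxy-3,5-bis(methoxymethoxy)benzene | COCOc1cc(OC)cc(OCOC)c1 | intermediate
3 | 4-methoxy-2,6-bis(methoxymethoxy)phenyllithium (not isolated) | [Li]c1c(OCOC)cc(OC)cc1OCOC | intermediate
4 | 2-bromo-5-methoxy-1,3-bis(methoxymethoxy)benzene | COCOc1cc(OC)cc(OCOC)c1Br | intermediate
5 | 2-bromo-5-methoxybenzene-1,3-diol | COc1cc(O)c(Br)c(O)c1 | intermediate
6 | 4-bromo-3,5-bis(tert-butyldimethylsilyloxy)anisole | COc1cc(O[Si](C)(C)C(C)(C)C)c(Br)c(O[Si](C)(C)C(C)(C)C)c1 | intermediate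
7 | 3-bromo-4-hydroxyphenylacetic acid | OC(=O)Cc1ccc(O)c(Br)c1 | starting material
8 | 2,2,2-trichloroethanol | OCC(Cl)(Cl)Cl | starting material
9 | 2,2,2-trichloroethyl 2-(3-bromo-4-hydroxyphenyl)acetate | Oc1ccc(CC(=O)OCC(Cl)(Cl)Cl)cc1Br | intermediate
10 | 2,2,2-trichloroethyl 2-[3-bromo-4-(triisopropylsilyloxy)phenyl]acetate | CC(C)[Si](Oc1ccc(CC(=O)OCC(Cl)(Cl)Cl)cc1Br)(C(C)C)C(C)C | intermediate
11 | 2,2,2-trichloroethyl 2-diazo-2-[3-bromo-4-(triisopropylsilyloxy)phenyl]acetate | Brc1cc(C(=[N+]=[N-])C(=O)OCC(Cl)(Cl)Cl)ccc1O[Si](C(C)C)(C(C)C)C(C)C | intermediate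
12 | rhodium carbene from 11 (not isolated; second rhodium and carboxylate ligands omitted in the SMILES) | Brc1cc(C(=[Rh])C(=O)OCC(Cl)(Cl)Cl)ccc1O[Si](C(C)C)(C(C)C)C(C)C | intermediate
13 | 2,2,2-trichloroethyl (R)-3-[4-bromo-3,5-bis(tert-butyldimethylsilyloxy)phenoxy]-2-[3-bromo-4-(triisopropylsilyloxy)phenyl]propanoate | Brc1cc([C@@H](C(=O)OCC(Cl)(Cl)Cl)COc2cc(O[Si](C)(C)C(C)(C)C)c(Br)c(O[Si](C)(C)C(C)(C)C)c2)ccc1O[Si](C(C)C)(C(C)C)C(C)C | intermediate
14 | (R)-3-[4-bromo-3,5-bis(tert-butyldimethylsilyloxy)phenoxy]-2-[3-bromo-4-(triisopropylsilyloxy)phenyl]propanoic acid | Brc1cc([C@@H](C(=O)O)COc2cc(O[Si](C)(C)C(C)(C)C)c(Br)c(O[Si](C)(C)C(C)(C)C)c2)ccc1O[Si](C(C)C)(C(C)C)C(C)C | intermediate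
15 | (R)-3-[4-bromo-3,5-bis(tert-butyldimethylsilyloxy)phenoxy]-2-[3-bromo-4-(triisopropylsilyloxy)phenyl]propanoyl chloride (not isolated) | Brc1cc([C@@H](C(=O)Cl)COc2cc(O[Si](C)(C)C(C)(C)C)c(Br)c(O[Si](C)(C)C(C)(C)C)c2)ccc1O[Si](C(C)C)(C(C)C)C(C)C | intermediate
16 | (3R)-6-bromo-3-[3-bromo-4-(triisopropylsilyloxy)phenyl]-5,7-bis(tert-butyldimethylsilyloxy)chroman-4-one | Brc1cc([C@@H]2COc3cc(O[Si](C)(C)C(C)(C)C)c(Br)c(O[Si](C)(C)C(C)(C)C)c3C2=O)ccc1O[Si](C(C)C)(C(C)C)C(C)C | intermediate
17 | tributyl(3-methylbut-2-enyl)stannane | CC(C)=CC[Sn](CCCC)(CCCC)CCCC | starting material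
18 | (3R)-5,7-bis(tert-butyldimethylsilyloxy)-6-(3-methylbut-2-enyl)-3-[3-(3-methylbut-2-enyl)-4-(triisopropylsilyloxy)phenyl]chroman-4-one | CC(C)=CCc1cc([C@@H]2COc3cc(O[Si](C)(C)C(C)(C)C)c(CC=C(C)C)c(O[Si](C)(C)C(C)(C)C)c3C2=O)ccc1O[Si](C(C)C)(C(C)C)C(C)C | intermediate
19 | (3R)-5,7-dihydroxy-3-[4-hydroxy-3-(3-methylbut-2-enyl)phenyl]-6-(3-methylbut-2-enyl)chroman-4-one | CC(C)=CCc1cc([C@@H]2COc3cc(O)c(CC=C(C)C)c(O)c3C2=O)ccc1O | target

**Count**
Total steps: 12. Longest linear sequence: 9 (steps 1–4, then 8–12). The ring B branch (steps 5–7) joins at step 8.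

**Steps most likely to fail**

Step 8. The carbene may attack the very electron-rich ring carbons instead of the methyl group. Carbene dimerisation may outrun a slow insertion, and facial discrimination may drop with so crowded an ether.
- The fallback disarms ring A electronically instead of only shielding it. It sets out from 5.
- 2,2,2-Trichloroethyl chloroformate and pyridine in CH2Cl2 convert 5 into 4-bromo-3,5-bis(2,2,2-trichloroethoxycarbonyloxy)anisole F1. Its carbonate CH2 groups are as inert to the carbene as the ester CH2 of 11, and its arene lies closer to the halogenated anisoles for which the insertion is established.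
- Insertion of 12 under the conditions of step 8 gives 2,2,2-trichloroethyl (R)-3-[4-bromo-3,5-bis(2,2,2-trichloroethoxycarbonyloxy)phenoxy]-2-[3-bromo-4-(triisopropylsilyloxy)phenyl]propanoate F2.
- Zn dust in AcOH/THF removes the ester and both carbonates in one operation and gives (R)-3-(4-bromo-3,5-dihydroxyphenoxy)-2-[3-bromo-4-(triisopropylsilyloxy)phenyl]propanoic acid F3.
- TBSCl and imidazole in DMF give the tert-butyldimethylsilyl ester of 14 F4. A mildly acidic aqueous work-up hydrolyses only the silyl ester, and the route is rejoined at 14, one step longer than the main line.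

Step 11. Transfer of the bulky prenyl group to the arylpalladium at C6, which is flanked by two silyl ethers, may be sluggish. Allylic transposition to the branched isomer may occur, and heating may last long enough for C3 to racemise through the enol.
- The fallback builds each prenyl group in two stages. It sets out from 16.
- Allyltributylstannane with Pd(P(t-Bu)3)2 in toluene at 50–60 °C transfers the smaller allyl group, which has no regiochemical ambiguity. This gives (3R)-6-allyl-3-[3-allyl-4-(triisopropylsilyloxy)phenyl]-5,7-bis(tert-butyldimethylsilyloxy)chroman-4-one F7.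
- Double cross-metathesis with excess 2-methylbut-2-ene and RuCl2(=CHPh)(PCy3)(H2IMes) (second-generation Grubbs catalyst) in CH2Cl2 at 35–40 °C, a neutral and standard allyl-to-prenyl conversion, rejoins the route at 18.

Step 10. Closure may be slow at a ring carbon shielded by a silyl ether. The silyl group peri to the new carbonyl may be lost, and configuration at C3 may erode through enolisation of the acid chloride or of the ketone in the acidic medium.
- The fallback moves the origin of the C3 configuration behind the ring closure, so the closure can be forced. It sets out from 14.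
- Chloride 15 is cyclised with SnCl4 in CH2Cl2 at 0 °C → rt without regard to C3. This gives racemic or partly racemised 6-bromo-3-[3-bromo-4-(triisopropylsilyloxy)phenyl]-5,7-bis(tert-butyldimethylsilyloxy)chroman-4-one F5.
- Noyori–Ikariya transfer hydrogenation under dynamic kinetic resolution follows (RuCl(p-cymene)[(R,R)-TsDPEN], HCO2H/Et3N, EtOAc, 40 °C). This is a known treatment of isoflavanones, in which the enantiomers interconvert through the enol and only one is reduced.
- The product is (3R,4R)-cis-6-bromo-3-[3-bromo-4-(triisopropylsilyloxy)phenyl]-5,7-bis(tert-butyldimethylsilyloxy)chroman-4-ol F6.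
- Dess–Martin periodinane in CH2Cl2 at 0 °C rejoins the route at 16.

**Further compounds**
F1 | step 8 | 4-bromo-3,5-bis(2,2,2-trichloroethoxycarbonyloxy)anisole | COc1cc(OC(=O)OCC(Cl)(Cl)Cl)c(Br)c(OC(=O)OCC(Cl)(Cl)Cl)c1
F2 | step 8 | 2,2,2-trichloroethyl (R)-3-[4-bromo-3,5-bis(2,2,2-trichloroethoxycarbonyloxy)phenoxy]-2-[3-bromo-4-(triisopropylsilyloxy)phenyl]propanoate | Brc1cc([C@@H](C(=O)OCC(Cl)(Cl)Cl)COc2cc(OC(=O)OCC(Cl)(Cl)Cl)c(Br)c(OC(=O)OCC(Cl)(Cl)Cl)c2)ccc1O[Si](C(C)C)(C(C)C)C(C)C
F3 | step 8 | (R)-3-(4-bromo-3,5-dihydroxyphenoxy)-2-[3-bromo-4-(triisopropylsilyloxy)phenyl]propanoic acid | Brc1cc([C@@H](C(=O)O)COc2cc(O)c(Br)c(O)c2)ccc1O[Si](C(C)C)(C(C)C)C(C)C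
F4 | step 8 | tert-butyldimethylsilyl ester of 14 | Brc1cc([C@@H](C(=O)O[Si](C)(C)C(C)(C)C)COc2cc(O[Si](C)(C)C(C)(C)C)c(Br)c(O[Si](C)(C)C(C)(C)C)c2)ccc1O[Si](C(C)C)(C(C)C)C(C)C
F5 | step 10 | racemic 6-bromo-3-[3-bromo-4-(triisopropylsilyloxy)phenyl]-5,7-bis(tert-butyldimethylsilyloxy)chroman-4-one | Brc1cc(C2COc3cc(O[Si](C)(C)C(C)(C)C)c(Br)c(O[Si](C)(C)C(C)(C)C)c3C2=O)ccc1O[Si](C(C)C)(C(C)C)C(C)C
F6 | step 10 | (3R,4R)-cis-6-bromo-3-[3-bromo-4-(triisopropylsilyloxy)phenyl]-5,7-bis(tert-butyldimethylsilyloxy)chroman-4-ol | Brc1cc([C@@H]2COc3cc(O[Si](C)(C)C(C)(C)C)c(Br)c(O[Si](C)(C)C(C)(C)C)c3[C@@H]2O)ccc1O[Si](C(C)C)(C(C)C)C(C)C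
F7 | step 11 | (3R)-6-allyl-3-[3-allyl-4-(triisopropylsilyloxy)phenyl]-5,7-bis(tert-butyldimethylsilyloxy)chroman-4-one | C=CCc1cc([C@@H]2COc3cc(O[Si](C)(C)C(C)(C)C)c(CC=C)c(O[Si](C)(C)C(C)(C)C)c3C2=O)ccc1O[Si](C(C)C)(C(C)C)C(C)C
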